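**Retrosynthetic overview** (drimane numbering: C3 = CH–OAc, C4 = CMe2, C6 = C=O, C7=C8, C9 carries C11H2–OAr, C10 carries the angular methyl)
1. Target ⇐ C3 silyl ether → acetate exchange; enone ⇐ Saegusa–Ito oxidation of a C6 silyl enol ether; C11–OAr ⇐ Mitsunobu etherification of the C11 alcohol with umbelliferone.
2. Decalin ⇐ one operation on an acyclic hydroxy enone: silylation, then intramolecular double Michael reaction (formal intramolecular Diels–Alder) of the 2-silyloxy-diene C5–C8 onto the (E)-enoate C9=C10, forming C5–C10 and C8–C9.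
3. Hydroxy enone ⇐ (E)-propenyllithium + gem-dimethyl γ-lactone ⇐ hydroboration and oxidative lactonisation of a reverse-prenylated alcohol ⇐ catalytic asymmetric tert-prenylation (sets C3) of an aldehyde ⇐ selective ozonolysis of methyl (E)-geranate.
4. Ring order: no carbocycle exists before step 6; ring A and ring B form together there, and C3 in the tether controls C5, C9 and C10.

Assumption: commercial methyl geranate is taken as the pure (2E) isomer, and (R)-SEGPHOS as the ligand enantiomer that gives the (6R) alcohol in step 2 (its mirror image is used if the sense is the reverse).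

**Step 1**
Reactants: 1 methyl (2E)-3,7-dimethylocta-2,6-dienoate (methyl geranate)
Product: 3 methyl (2E)-3-methyl-6-oxohex-2-enoate, via secondary ozonide 2 (not isolated)
Conditions: O3, CH2Cl2, −78 °C; then Me2S, −78 °C → rt
Reagents that add atoms: ozone, [O-][O+]=O
Why: Chemoselective ozonolysis, in which the electron-rich trisubstituted 6,7-alkene is cleaved far faster than the ester-conjugated 2,3-alkene, so the (E)-enoate survives and no stereocentre is involved.

**Step 2**
Reactants: 3 methyl (2E)-3-methyl-6-oxohex-2-enoate; 4 3-methylbuta-1,2-diene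
Product: 5 methyl (2E,6R)-6-hydroxy-3,7,7-trimethylnona-2,8-dienoate
Conditions: [Ir(cod)Cl]2 (2.5 mol %), (R)-SEGPHOS [(R)-5,5′-bis(diphenylphosphino)-4,4′-bi-1,3-benzodioxole] (5 mol %), 4-cyano-3-nitrobenzoic acid (10 mol %), Cs2CO3 (20 mol %), i-PrOH (2 equiv), toluene, 60 °C
Reagents that add atoms: none
Why: Iridium-catalysed transfer-hydrogenative carbonyl reverse prenylation (Krische type), in which the allene is hydrometalated to a prenyl–iridium species that adds through its dimethyl-substituted terminus in a closed chair transition state, the chiral bisphosphine complex selecting the aldehyde face to set C3 as (6R) and create the quaternary C4.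

**Step 3**
Reactants: 5 methyl (2E,6R)-6-hydroxy-3,7,7-trimethylnona-2,8-dienoate
Product: 7 methyl (2E,6R)-6,9-dihydroxy-3,7,7-trimethylnon-2-enoate, via B-alkyl-9-BBN borane 6 (not isolated)
Conditions: 9-BBN (2 equiv), THF, 0 °C → rt; then 30% H2O2, aq NaOAc, 0 °C → rt
Reagents that add atoms: hydrogen peroxide, OO
Why: Anti-Markovnikov hydroboration–oxidation, in which 9-BBN adds only to the terminal vinyl group (the conjugated trisubstituted enoate is inert) and buffered peroxide gives the primary alcohol without touching the ester or C3.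

**Step 4**
Reactants: 7 methyl (2E,6R)-6,9-dihydroxy-3,7,7-trimethylnon-2-enoate
Product: 9 methyl (2E)-5-[(2R)-3,3-dimethyl-5-oxooxolan-2-yl]-3-methylpent-2-enoate, via lactol 8 (not isolated)
Conditions: TEMPO (2,2,6,6-tetramethylpiperidin-1-oxyl, 20 mol %), PhI(OAc)2 (2.5 equiv), CH2Cl2, rt
Reagents that add atoms: none
Why: TEMPO/PhI(OAc)2 oxidative lactonisation of a 1,4-diol, in which the primary alcohol is oxidised selectively, the aldehyde closes onto the C3 hydroxyl and the lactol is oxidised on to the γ-lactone with the C3 configuration retained.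

**Step 5**
Reactants: 9 methyl (2E)-5-[(2R)-3,3-dimethyl-5-oxooxolan-2-yl]-3-methylpent-2-enoate; 10 (E)-1-bromoprop-1-ene
Product: 12 methyl (2E,6R,10E)-6-hydroxy-3,7,7-trimethyl-9-oxododeca-2,10-dienoate, via (E)-prop-1-enyllithium 11 (not isolated)
Conditions: 10 (1.15 equiv), t-BuLi (2.3 equiv), Et2O, −78 °C; then 9, THF, −78 °C; aq NH4Cl at −78 °C
Reagents that add atoms: none
Why: Single acyl substitution of a lactone by an alkenyllithium, in which Li–Br exchange with retention gives the (E)-alkenyllithium that attacks the γ-lactone much faster than the conjugated β,β-disubstituted methyl ester, and the lithium hemiketal is stable at −78 °C so that cold quench releases the propenyl ketone without over-addition.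

**Step 6**
Reactants: 12 methyl (2E,6R,10E)-6-hydroxy-3,7,7-trimethyl-9-oxododeca-2,10-dienoate
Product: 14 methyl (1R,2R,4aS,6R,8aR)-4,6-bis[(tert-butyldimethylsilyl)oxy]-2,5,5,8a-tetramethyl-1,2,4a,5,6,7,8,8a-octahydronaphthalene-1-carboxylate, via bis-silyl triene 13 (not isolated)
Conditions: TBSOTf (3.5 equiv), Et3N (5 equiv), ClCH2CH2Cl, −30 °C → rt, then 60 °C
Reagents that add atoms: tert-butyldimethylsilyl trifluoromethanesulfonate, CC(C)(C)[Si](C)(C)OS(=O)(=O)C(F)(F)F
Why: Silyl-triflate-promoted intramolecular double Michael reaction of a 2-silyloxy-diene with an enoate (formal intramolecular Diels–Alder reaction), in which O-silylation and (Z)-selective enol silylation give the cross-conjugated dienol ether whose C5 attacks C10 of the activated (E)-enoate through a chair-like tether with the C3 silyloxy group equatorial and the ketene silyl acetal then closes on C8 in the ester-endo arrangement, so that ring A and ring B form together with the C10 methyl cis to the C3 oxygen, a trans ring fusion at C5 and the C9 ester cis to the C10 methyl (from the E-alkene), the C8 methyl centre being inconsequential because it is erased in step 9.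

**Step 7**
Reactants: 14 methyl (1R,2R,4aS,6R,8aR)-4,6-bis[(tert-butyldimethylsilyl)oxy]-2,5,5,8a-tetramethyl-1,2,4a,5,6,7,8,8a-octahydronaphthalene-1-carboxylate
Product: 15 [(1R,2S,4aS,6R,8aS)-4,6-bis[(tert-butyldimethylsilyl)oxy]-2,5,5,8a-tetramethyl-1,2,4a,5,6,7,8,8a-octahydronaphthalen-1-yl]methanol
Conditions: i-Bu2AlH (3 equiv), CH2Cl2, −78 → −20 °C; aq potassium sodium tartrate (KNaC4H4O6) work-up
Reagents that add atoms: none
Why: Hydride reduction of the ester to the primary alcohol, in which the silyl enol ether serves as a masked C6 ketone and no stereocentre is touched (descriptor changes are only CIP changes).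

**Step 8**
Reactants: 15 [(1R,2S,4aS,6R,8aS)-4,6-bis[(tert-butyldimethylsilyl)oxy]-2,5,5,8a-tetramethyl-1,2,4a,5,6,7,8,8a-octahydronaphthalen-1-yl]methanol; 16 7-hydroxy-2H-chromen-2-one (umbelliferone)
Product: 17 7-{[(1R,2S,4aS,6R,8aS)-4,6-bis[(tert-butyldimethylsilyl)oxy]-2,5,5,8a-tetramethyl-1,2,4a,5,6,7,8,8a-octahydronaphthalen-1-yl]methoxy}-2H-chromen-2-one
Conditions: PPh3 (1.5 equiv), DIAD (1.5 equiv), THF, 0 → 40 °C
Reagents that add atoms: none
Why: Mitsunobu etherification, in which the acidic phenol (pKa about 7.8) is O-alkylated by the primary alkoxyphosphonium ion at a non-stereogenic carbon under neutral conditions that spare both silyl groups.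

**Step 9**
Reactants: 17 7-{[(1R,2S,4aS,6R,8aS)-4,6-bis[(tert-butyldimethylsilyl)oxy]-2,5,5,8a-tetramethyl-1,2,4a,5,6,7,8,8a-octahydronaphthalen-1-yl]methoxy}-2H-chromen-2-one
Product: 18 7-{[(1R,4aS,6R,8aS)-6-[(tert-butyldimethylsilyl)oxy]-2,5,5,8a-tetramethyl-4-oxo-1,4,4a,5,6,7,8,8a-octahydronaphthalen-1-yl]methoxy}-2H-chromen-2-one
Conditions: Pd(OAc)2 (1.2 equiv), MeCN, rt → 40 °C
Reagents that add atoms: none
Why: Saegusa–Ito oxidation, in which Pd(OAc)2 turns the silyl enol ether into a palladium enolate and β-hydride elimination, possible only toward C8, gives the C7=C8 enone and removes the C8 stereocentre without base, so C5 and C9 are not epimerised and the aryloxy group is not eliminated.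

**Step 10**
Reactants: 18 7-{[(1R,4aS,6R,8aS)-6-[(tert-butyldimethylsilyl)oxy]-2,5,5,8a-tetramethyl-4-oxo-1,4,4a,5,6,7,8,8a-octahydronaphthalen-1-yl]methoxy}-2H-chromen-2-one
Product: 19 (2R,4aS,5R,8aS)-1,1,4a,6-tetramethyl-8-oxo-5-{[(2-oxo-2H-chromen-7-yl)oxy]methyl}-1,2,3,4,4a,5,8,8a-octahydronaphthalen-2-yl acetate
Conditions: Ac2O (5 equiv), Cu(OTf)2 (10 mol %), CH2Cl2, 0 °C → rt
Reagents that add atoms: acetic anhydride, CC(=O)OC(C)=O
Why: Lewis-acid-catalysed acylative cleavage of a silyl ether (direct silyl ether to acetate exchange), in which activated acetic anhydride acylates the ether oxygen and the silyl group leaves as silyl acetate, with retention at C3 because the C–O bond is never broken.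

**Compound list**
1 | methyl (2E)-3,7-dimethylocta-2,6-dienoate (methyl geranate) | COC(=O)/C=C(\C)CCC=C(C)C | starting material
2 | methyl (2E)-5-(5,5-dimethyl-1,2,4-trioxolan-3-yl)-3-methylpent-2-enoate (secondary ozonide, racemic at the ring carbon) | COC(=O)/C=C(\C)CCC1OOC(C)(C)O1 | intermediate (not isolated)
3 | methyl (2E)-3-methyl-6-oxohex-2-enoate | COC(=O)/C=C(\C)CCC=O | intermediate
4 | 3-methylbuta-1,2-diene | CC(C)=C=C | starting material
5 | methyl (2E,6R)-6-hydroxy-3,7,7-trimethylnona-2,8-dienoate | COC(=O)/C=C(\C)CC[C@@H](O)C(C)(C)C=C | intermediate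
6 | methyl (2E,6R)-9-(9-borabicyclo[3.3.1]nonan-9-yl)-6-hydroxy-3,7,7-trimethylnon-2-enoate | COC(=O)/C=C(\C)CC[C@@H](O)C(C)(C)CCB1C2CCCC1CCC2 | intermediate (not isolated)
7 | methyl (2E,6R)-6,9-dihydroxy-3,7,7-trimethylnon-2-enoate | COC(=O)/C=C(\C)CC[C@@H](O)C(C)(C)CCO | intermediate
8 | methyl (2E)-5-[(2R)-5-hydroxy-3,3-dimethyloxolan-2-yl]-3-methylpent-2-enoate (lactol, both epimers at the hemiacetal carbon) | COC(=O)/C=C(\C)CC[C@@H]1C(C)(C)CC(O)O1 | intermediate (not isolated)
9 | methyl (2E)-5-[(2R)-3,3-dimethyl-5-oxooxolan-2-yl]-3-methylpent-2-enoate | COC(=O)/C=C(\C)CC[C@@H]1C(C)(C)CC(=O)O1 | intermediate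
10 | (E)-1-bromoprop-1-ene | C/C=C/Br | starting material
11 | (E)-prop-1-enyllithium | C/C=C/[Li] | intermediate (not isolated)
12 | methyl (2E,6R,10E)-6-hydroxy-3,7,7-trimethyl-9-oxododeca-2,10-dienoate | COC(=O)/C=C(\C)CC[C@@H](O)C(C)(C)CC(=O)/C=C/C | intermediate
13 | methyl (2E,6R,8Z,10E)-6,9-bis[(tert-butyldimethylsilyl)oxy]-3,7,7-trimethyldodeca-2,8,10-trienoate | COC(=O)/C=C(\C)CC[C@@H](O[Si](C)(C)C(C)(C)C)C(C)(C)/C=C(\O[Si](C)(C)C(C)(C)C)/C=C/C | intermediate (not isolated)
14 | methyl (1R,2R,4aS,6R,8aR)-4,6-bis[(tert-butyldimethylsilyl)oxy]-2,5,5,8a-tetramethyl-1,2,4a,5,6,7,8,8a-octahydronaphthalene-1-carboxylate | CC(C)(C)[Si](C)(C)O[C@@H]1CC[C@@]2(C)[C@H](C(=O)OC)[C@H](C)C=C(O[Si](C)(C)C(C)(C)C)[C@@H]2C1(C)C | intermediate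
15 | [(1R,2S,4aS,6R,8aS)-4,6-bis[(tert-butyldimethylsilyl)oxy]-2,5,5,8a-tetramethyl-1,2,4a,5,6,7,8,8a-octahydronaphthalen-1-yl]methanol | CC(C)(C)[Si](C)(C)O[C@@H]1CC[C@@]2(C)[C@H](CO)[C@H](C)C=C(O[Si](C)(C)C(C)(C)C)[C@@H]2C1(C)C | intermediate
16 | 7-hydroxy-2H-chromen-2-one (umbelliferone) | Oc1ccc2ccc(=O)oc2c1 | starting material
17 | 7-{[(1R,2S,4aS,6R,8aS)-4,6-bis[(tert-butyldimethylsilyl)oxy]-2,5,5,8a-tetramethyl-1,2,4a,5,6,7,8,8a-octahydronaphthalen-1-yl]methoxy}-2H-chromen-2-one | CC(C)(C)[Si](C)(C)O[C@@H]1CC[C@@]2(C)[C@H](COc3ccc4ccc(=O)oc4c3)[C@H](C)C=C(O[Si](C)(C)C(C)(C)C)[C@@H]2C1(C)C | intermediate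
18 | 7-{[(1R,4aS,6R,8aS)-6-[(tert-butyldimethylsilyl)oxy]-2,5,5,8a-tetramethyl-4-oxo-1,4,4a,5,6,7,8,8a-octahydronaphthalen-1-yl]methoxy}-2H-chromen-2-one | CC(C)(C)[Si](C)(C)O[C@@H]1CC[C@@]2(C)[C@H](COc3ccc4ccc(=O)oc4c3)C(C)=CC(=O)[C@@H]2C1(C)C | intermediate
19 | (2R,4aS,5R,8aS)-1,1,4a,6-tetramethyl-8-oxo-5-{[(2-oxo-2H-chromen-7-yl)oxy]methyl}-1,2,3,4,4a,5,8,8a-octahydronaphthalen-2-yl acetate | CC(=O)O[C@@H]1CC[C@@]2(C)[C@H](COc3ccc4ccc(=O)oc4c3)C(C)=CC(=O)[C@@H]2C1(C)C | target

**Step count and risks**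
Total steps: 10. Longest linear sequence: 10 steps (1 → 19).

The steps most likely to fail are step 6, step 8 and step 10.

If the one-pot silylation and double Michael cascade of step 6 stalls at the quaternary C10 or gives a poor ring-fusion ratio, the work is split and run at the ketone level under anionic control. Setting out from 12, only the hydroxyl is silylated (TBSOTf, 2,6-lutidine, CH2Cl2, −78 °C) to give methyl (2E,6R,10E)-6-[(tert-butyldimethylsilyl)oxy]-3,7,7-trimethyl-9-oxododeca-2,10-dienoate F1. Treating this with LiN(SiMe3)2 (THF, −78 → 0 °C) forms the kinetic cross-conjugated lithium dienolate, which undergoes the Michael–Michael sequence to the bicyclic keto ester methyl (1R,2R,4aS,6R,8aR)-6-[(tert-butyldimethylsilyl)oxy]-2,5,5,8a-tetramethyl-4-oxodecahydronaphthalene-1-carboxylate F2. Because C5 and C9 are both next to carbonyl groups here, a cis ring fusion or an axial ester can be corrected by equilibration (NaOMe, MeOH). Enol silylation of the ketone toward the less hindered C7 (TBSOTf, Et3N, CH2Cl2, 0 °C) then comes back to the route at 14.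

If the Mitsunobu reaction of step 8 is too slow at the β-branched C11 carbinol, the C–O bond is made from the aryl side instead. Setting out from 15, the alcohol is coupled with commercial 7-bromo-2H-chromen-2-one by palladium-catalysed C–O cross-coupling (Pd(OAc)2, t-BuBrettPhos, Cs2CO3, toluene, 80 °C). This needs no substitution at the hindered carbon and comes back to the route at 17; no new compound arises on the way (none, F0).

If the hindered C3 silyl ether resists the direct exchange of step 10, or the enone suffers under the Lewis acid, deprotection and acylation are separated. Setting out from 18, the silyl group is removed with HF·pyridine (THF/pyridine, 0 °C → rt) to give 7-{[(1R,4aS,6R,8aS)-6-hydroxy-2,5,5,8a-tetramethyl-4-oxo-1,4,4a,5,6,7,8,8a-octahydronaphthalen-1-yl]methoxy}-2H-chromen-2-one F3. Acetylation (Ac2O, pyridine, catalytic DMAP, CH2Cl2, 0 °C) then comes back to the route at 19.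

**Further compounds**
F1 | step 6 | methyl (2E,6R,10E)-6-[(tert-butyldimethylsilyl)oxy]-3,7,7-trimethyl-9-oxododeca-2,10-dienoate | COC(=O)/C=C(\C)CC[C@@H](O[Si](C)(C)C(C)(C)C)C(C)(C)CC(=O)/C=C/C
F2 | step 6 | methyl (1R,2R,4aS,6R,8aR)-6-[(tert-butyldimethylsilyl)oxy]-2,5,5,8a-tetramethyl-4-oxodecahydronaphthalene-1-carboxylate | CC(C)(C)[Si](C)(C)O[C@@H]1CC[C@@]2(C)[C@H](C(=O)OC)[C@H](C)CC(=O)[C@@H]2C1(C)C
F0 | step 8 | none | none
F3 | step 10 | 7-{[(1R,4aS,6R,8aS)-6-hydroxy-2,5,5,8a-tetramethyl-4-oxo-1,4,4a,5,6,7,8,8a-octahydronaphthalen-1-yl]methoxy}-2H-chromen-2-one | O[C@@H]1CC[C@@]2(C)[C@H](COc3ccc4ccc(=O)oc4c3)C(C)=CC(=O)[C@@H]2C1(C)C
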